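**Strategy.** Everything rests on opening the enolised β-diketone ring (ring D: D-1 C=O, D-2, D-3 C–OH, quaternary D-4, D-5 C–OMe, D-6 C–Me) across D-1–D-2 and D-3–D-4. One operation, a crossed Claisen/Dieckmann annulation, joins a four-carbon dienolate (D-4, D-5, D-6, D-1, methyl enol ether already in place) to a two-carbon aryl-ester unit (D-2, D-3): the γ-carbon is acylated at quaternary D-4, then the ketone enolate closes onto the ester. The precursor is a dihydrocoumarin fused to the masked (2S)-flavanone; its lactone is a temporary ring that activates D-3, carries the benzylic R centre and releases 7-OH. The step exploits the vinylogous-acid unit D-1/D-2/D-3 beside quaternary D-4.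

Key step: step 9

Remark: (S)-pinocembrin, the natural (2S)-5,7-dihydroxyflavanone, is assumed to be commercial and supplies C-2; flavanone positions carry their usual numbers (O-1 to C-8a), ring D the labels D-1 to D-6 given above.

Step 1
Reactants: 1 (S)-pinocembrin
Product: 2 7-O-MOM-pinocembrin
Conditions: MOMCl (1.1 equiv), iPr2NEt, CH2Cl2, 0 °C
Reagents that add atoms: chloromethyl methyl ether, COCCl
Why: Williamson-type O-alkylation that should select the 7-OH (most acidic, not hydrogen-bonded) over the chelated 5-OH, the amine base at 0 °C being too weak to open the flavanone at C-2.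

Step 2
Reactants: 2 7-O-MOM-pinocembrin
Product: 3 6-iodo-7-O-MOM-pinocembrin
Conditions: BnMe3N[ICl2] (1.05 equiv), CaCO3, CH2Cl2–MeOH, rt, dark
Reagents that add atoms: benzyltrimethylammonium dichloroiodate, C[N+](C)(C)Cc1ccccc1.Cl[I-]Cl
Why: Electrophilic aromatic iodination in which the free 5-OH should direct iodine to its ortho position C-6 rather than to C-8 (flanked by two ether oxygens), with CaCO3 buffering HCl so that the MOM ether and C-2 survive.

Step 3
Reactants: 3 6-iodo-7-O-MOM-pinocembrin
Product: 4 7-O-MOM-strobopinin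
Conditions: Me4Sn (3 equiv), Pd(PPh3)4 (5 mol %), CuI (10 mol %), DMF, 80 °C
Reagents that add atoms: tetramethylstannane, C[Sn](C)(C)C
Why: Stille cross-coupling of the aryl iodide under neutral conditions (no base that could open the flavanone), CuI assisting transmetalation at the doubly ortho-substituted carbon.

Step 4
Reactants: 4 7-O-MOM-strobopinin
Product: 5 (S)-strobopinin
Conditions: 3 M HCl, MeOH, 50 °C
Reagents that add atoms: none
Why: Acid-catalysed acetal exchange with methanol removes the MOM group, flavanones being configurationally stable to dilute acid.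

Step 5
Reactants: 5 (S)-strobopinin; 6 (E)-4-methylpent-2-enal
Product: 8 flavanone-fused dihydrocoumarin (lactone O-7/C-8; isopropyl carbon R), via lactol 7 (not isolated)
Conditions: (R)-2-[diphenyl(trimethylsilyloxy)methyl]pyrrolidine (20 mol %), PhCO2H (20 mol %), toluene, rt; then CH2Cl2, pyridinium chlorochromate [C5H5NH][CrO3Cl], NaOAc, rt
Reagents that add atoms: none
Why: Iminium-ion-catalysed asymmetric Friedel–Crafts conjugate addition at C-8 (the only free arene position), hemiacetal closure with the neighbouring 7-OH and lactol oxidation; the diphenyl(silyloxy)methyl group shields one face of the (E)-iminium ion, so the R catalyst should deliver the arene to the β-face that gives the R centre (standard shielding model), and C-2 is untouched.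

Step 6
Reactants: 8 flavanone-fused dihydrocoumarin
Product: 9 bis-TBS lactone (5-O-TBS; C-4 ketone as TBS dienol ether)
Conditions: TBSOTf (2.5 equiv), Et3N (4 equiv), CH2Cl2, −78 → 0 °C, dark; Et3N-deactivated silica
Reagents that add atoms: tert-butyldimethylsilyl triflate, CC(C)(C)[Si](C)(C)OS(=O)(=O)C(F)(F)F
Why: Soft enolisation–silylation turns the C-4 ketone into its silyl enol ether without a free enolate and silylates 5-OH, which masks the β-aryloxy ketone against E1cB ring opening (loss of C-2) in the basic key step.

Step 7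
Reactants: 10 methyl 4-methyl-3-oxopentanoate
Product: 11 methyl 2,4-dimethyl-3-oxopentanoate
Conditions: MeI (1.05 equiv), K2CO3, acetone, 50 °C
Reagents that add atoms: iodomethane, CI
Why: C-alkylation of the β-keto ester enolate installs the future D-6 methyl group.

Step 8
Reactants: 11 methyl 2,4-dimethyl-3-oxopentanoate
Product: 12 methyl (E)-3-methoxy-2,4-dimethylpent-2-enoate
Conditions: NaH, THF–DMPU, 0 °C; Me2SO4, 0 °C → rt
Reagents that add atoms: dimethyl sulfate, COS(=O)(=O)OC
Why: O-alkylation of the dissociated sodium enolate by a hard electrophile in a dipolar aprotic medium (the hindered α-carbon disfavours C-alkylation) should give mainly the E enol ether, whose geometry is in any case erased in the dienolate of step 9.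

Step 9
Reactants: 9 bis-TBS lactone; 12 methyl (E)-3-methoxy-2,4-dimethylpent-2-enoate
Product: 15 bis-TBS-protected target, via lithium dienolate 13 (not isolated), via ring-opened keto ester 14 (not isolated)
Conditions: 12 (2.5 equiv), LiN(iPr)2 (2.5 equiv), THF–DMPU, −78 → −40 °C; then 9, −78 → 0 °C, dark; AcOH, −78 °C
Reagents that add atoms: none
Why: The γ-carbon of dienolate 13 adds to the aryl-ester carbonyl of 9 (crossed Claisen condensation, also reachable through the ketene that E1cB of the lactone enolate would give), which opens the temporary lactone ring, forms D-3–D-4 at the quaternary carbon and frees the 7-phenoxide in 14; excess 13 then enolises the new ketone toward D-2, and this enolate closes onto the methyl ester (Dieckmann condensation) to form D-1–D-2 with loss of methoxide. The closest known reaction types are the γ-acylation of β-alkoxy enoate dienolates by esters used in pyranone synthesis and the Dieckmann route from 5-oxo esters to cyclohexane-1,3-diones. The one new ring closes in a 6-(enolexo)-exo-trig mode. No stereocentre is created: the benzylic R centre is β to the reacting carbonyl and cannot epimerise by enolisation, and C-2 is held because the silyl dienol ether removes the ketone that would otherwise suffer E1cB ring opening. The step needs γ- over α-acylation and C- over O-cyclisation, and both should be secured thermodynamically, since an α-acylated ester (a non-enolisable β-keto ester) or an enol lactone can revert under the alkoxide present while the γ-path ends irreversibly in the stabilised dione enolate; an enoate geometry of 14 that cannot close should likewise be recycled by reversible alkoxide addition at the β-alkoxy acrylate.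

Step 10
Reactants: 15 bis-TBS-protected target
Product: 16 target
Conditions: HF·pyridine, THF–pyridine, 0 °C
Reagents that add atoms: none
Why: Fluoride cleavage of both Si–O bonds in a weakly acidic medium lets the enol tautomerise to the C-4 ketone without an enolate (C-2 retained), and the cold, non-basic conditions should avoid retro-Michael scission or cyclodehydration at the benzylic carbon.

**Compound list**
1 | (S)-pinocembrin, (2S)-5,7-dihydroxy-2-phenylchroman-4-one | Oc1cc(O)c2c(c1)O[C@H](c1ccccc1)CC2=O | starting material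
2 | (2S)-5-hydroxy-7-(methoxymethoxy)-2-phenylchroman-4-one | COCOc1cc(O)c2c(c1)O[C@H](c1ccccc1)CC2=O | intermediate
3 | (2S)-5-hydroxy-6-iodo-7-(methoxymethoxy)-2-phenylchroman-4-one | COCOc1c(I)c(O)c2c(c1)O[C@H](c1ccccc1)CC2=O | intermediate
4 | (2S)-5-hydroxy-7-(methoxymethoxy)-6-methyl-2-phenylchroman-4-one | COCOc1c(C)c(O)c2c(c1)O[C@H](c1ccccc1)CC2=O | intermediate
5 | (S)-strobopinin, (2S)-5,7-dihydroxy-6-methyl-2-phenylchroman-4-one | Oc1c(C)c(O)c2c(c1)O[C@H](c1ccccc1)CC2=O | intermediate
6 | (E)-4-methylpent-2-enal | CC(C)/C=C/C=O | starting material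
7 | lactol: (2S,10R)-5,8-dihydroxy-6-methyl-2-phenyl-10-(propan-2-yl)-2,3,9,10-tetrahydro-4H,8H-pyrano[2,3-f]chromen-4-one (hemiacetal between flavanone O-7 and the side-chain aldehyde, anomer mixture) | CC(C)[C@H]1CC(O)Oc2c(C)c(O)c3C(=O)C[C@@H](c4ccccc4)Oc3c21 | intermediate
8 | (2S,10R)-5-hydroxy-6-methyl-2-phenyl-10-(propan-2-yl)-2,3,9,10-tetrahydro-4H,8H-pyrano[2,3-f]chromene-4,8-dione (lactone ring closed between flavanone O-7 and C-8) | CC(C)[C@H]1CC(=O)Oc2c(C)c(O)c3C(=O)C[C@@H](c4ccccc4)Oc3c21 | intermediate
9 | (2S,10R)-4,5-bis(tert-butyldimethylsilyloxy)-6-methyl-2-phenyl-10-(propan-2-yl)-9,10-dihydro-2H,8H-pyrano[2,3-f]chromen-8-one | CC(C)[C@H]1CC(=O)Oc2c(C)c(O[Si](C)(C)C(C)(C)C)c3C(O[Si](C)(C)C(C)(C)C)=C[C@@H](c4ccccc4)Oc3c21 | intermediate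
10 | methyl 4-methyl-3-oxopentanoate | COC(=O)CC(=O)C(C)C | starting material
11 | methyl 2,4-dimethyl-3-oxopentanoate (racemic) | COC(=O)C(C)C(=O)C(C)C | intermediate
12 | methyl (E)-3-methoxy-2,4-dimethylpent-2-enoate | COC(=O)/C(C)=C(/OC)C(C)C | intermediate
13 | lithium 1,3-dimethoxy-2,4-dimethylpenta-1,3-dien-1-olate | [Li+].COC([O-])=C(C)C(OC)=C(C)C | intermediate
14 | lithium 7-phenoxide of methyl (6R)-6-[(2S)-4,5-bis(tert-butyldimethylsilyloxy)-7-hydroxy-6-methyl-2-phenyl-2H-chromen-8-yl]-3-methoxy-2,4,4,7-tetramethyl-5-oxooct-2-enoate (enoate geometry undefined) | [Li+].COC(=O)C(C)=C(OC)C(C)(C)C(=O)C[C@H](C(C)C)c1c([O-])c(C)c(O[Si](C)(C)C(C)(C)C)c2c1O[C@H](c1ccccc1)C=C2O[Si](C)(C)C(C)(C)C | intermediate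
15 | (2S)-4,5-bis(tert-butyldimethylsilyloxy)-8-[(1R)-1-(2-hydroxy-4-methoxy-3,3,5-trimethyl-6-oxocyclohexa-1,4-dien-1-yl)-2-methylpropyl]-6-methyl-2-phenyl-2H-chromen-7-ol | COC1=C(C)C(=O)C([C@@H](c2c(O)c(C)c(O[Si](C)(C)C(C)(C)C)c3c2O[C@H](c2ccccc2)C=C3O[Si](C)(C)C(C)(C)C)C(C)C)=C(O)C1(C)C | intermediate
16 | (2S)-5,7-dihydroxy-8-[(1R)-1-(2-hydroxy-4-methoxy-3,3,5-trimethyl-6-oxocyclohexa-1,4-dien-1-yl)-2-methylpropyl]-6-methyl-2-phenylchroman-4-one | COC1=C(C)C(=O)C([C@@H](c2c(O)c(C)c(O)c3c2O[C@H](c2ccccc2)CC3=O)C(C)C)=C(O)C1(C)C | target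

**Step count.** Total: 10 steps. Longest linear sequence: 8 steps (1–6, 9, 10); steps 7 and 8 form the side branch.

**Steps most likely to fail**

Step 9. Acyl transfer to the hindered γ-carbon may be outrun by enolisation and ketene chemistry of the lactone, or the lithium methoxide formed may strip the silyl dienol ether so that C-2 erodes. The fallback sets out from 12 and 5 and comes back at 16; it builds ring D on a simple substrate and unites the halves by a Michael reaction. The dienolate of 12 is acylated at the γ-carbon with N-acetylimidazole to give methyl 3-methoxy-2,4,4-trimethyl-5-oxohex-2-enoate F1. KOtBu in THF closes it (Dieckmann) to 3-hydroxy-5-methoxy-4,6,6-trimethylcyclohexa-2,4-dien-1-one F2. Knoevenagel condensation with isobutyraldehyde (L-proline cat.) gives the 2-(2-methylpropylidene) dione F3. Friedel–Crafts-type Michael addition of C-8 of 5 to F3 under a quinine-derived bifunctional squaramide (the quinidine series offering the opposite sense) should give 16. The benzylic epimer F4, a diastereomer, would be removed by chromatography.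

Step 5. The acyl-deactivated arene may add too slowly to the iminium ion, condense instead at the iminium carbon to a 2H-chromene, or add with poor facial selectivity. The fallback sets out from 5 and comes back at 8; it replaces catalyst control by a stronger acceptor and separation of diastereomers. 5 is heated with 5-(2-methylpropylidene)-2,2-dimethyl-1,3-dioxane-4,6-dione F5 (from Meldrum's acid and isobutyraldehyde) and Yb(OTf)3 (10 mol %) in MeNO2 at 60 °C. Conjugate addition at C-8 and lactonisation onto 7-OH with loss of acetone and CO2 should give 8 together with its epimer at the isopropyl carbon, the (2S,10S)-lactone F6, which is separated by chromatography or crystallisation.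

Step 6. Peri strain between the two silyloxy groups may leave the ketone unsilylated, or the monodentate silyl dienol ether may not last through step 9. The fallback sets out from 8 and comes back at 16; it uses one bridging protecting group instead of two separate ones. tBu2Si(OTf)2 and 2,6-lutidine tie O-5 and the C-4 enol oxygen into a six-membered ring, giving the cyclic di-tert-butylsilylene dienol ether F7. The same annulation with dienolate 13 should pass through the ring-opened silylene keto ester F8 to the silylene-protected target F9, and HF·pyridine then gives 16.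

**Further compounds**
F1 | step 9 | methyl 3-methoxy-2,4,4-trimethyl-5-oxohex-2-enoate | COC(=O)C(C)=C(OC)C(C)(C)C(C)=O
F2 | step 9 | 3-hydroxy-5-methoxy-4,6,6-trimethylcyclohexa-2,4-dien-1-one | COC1=C(C)C(=O)C=C(O)C1(C)C
F3 | step 9 | 5-methoxy-4,6,6-trimethyl-2-(2-methylpropylidene)cyclohex-4-ene-1,3-dione | CC(C)C=C1C(=O)C(C)=C(OC)C(C)(C)C1=O
F4 | step 9 | (2S)-5,7-dihydroxy-8-[(1S)-1-(2-hydroxy-4-methoxy-3,3,5-trimethyl-6-oxocyclohexa-1,4-dien-1-yl)-2-methylpropyl]-6-methyl-2-phenylchroman-4-one | COC1=C(C)C(=O)C([C@H](c2c(O)c(C)c(O)c3c2O[C@H](c2ccccc2)CC3=O)C(C)C)=C(O)C1(C)C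
F5 | step 5 | 2,2-dimethyl-5-(2-methylpropylidene)-1,3-dioxane-4,6-dione | CC(C)C=C1C(=O)OC(C)(C)OC1=O
F6 | step 5 | (2S,10S)-5-hydroxy-6-methyl-2-phenyl-10-(propan-2-yl)-2,3,9,10-tetrahydro-4H,8H-pyrano[2,3-f]chromene-4,8-dione | CC(C)[C@@H]1CC(=O)Oc2c(C)c(O)c3C(=O)C[C@@H](c4ccccc4)Oc3c21
F7 | step 6 | cyclic di-tert-butylsilylene dienol ether of lactone 8 (Si bridging O-5 and the C-4 enol oxygen) | CC(C)[C@H]1CC(=O)Oc2c(C)c3O[Si](C(C)(C)C)(C(C)(C)C)OC4=C[C@@H](c5ccccc5)Oc(c34)c21
F8 | step 6 | lithium 7-phenoxide of the ring-opened silylene keto ester (silylene analogue of 14) | [Li+].COC(=O)C(C)=C(OC)C(C)(C)C(=O)C[C@H](C(C)C)c1c([O-])c(C)c2O[Si](C(C)(C)C)(C(C)(C)C)OC3=C[C@@H](c4ccccc4)Oc1c23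
F9 | step 6 | silylene-protected target (silylene analogue of 15) | COC1=C(C)C(=O)C([C@@H](c2c(O)c(C)c3O[Si](C(C)(C)C)(C(C)(C)C)OC4=C[C@@H](c5ccccc5)Oc2c34)C(C)C)=C(O)C1(C)C
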